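## Retrosynthetic overview

1. Broussonetine S ⇐ anti-opening of a 3,4-epoxypyrrolidine (sets the trans-diol) plus hydrolysis of an N,O-carbonyl bridge.
2. That bridged epoxide ⇐ a 2,5-trans-3-pyrroline already carrying the full side chain, with C1′ corrected by Boc participation (inversion).
3. The C2–C1′ bond ⇐ allylboration of a C13 lactone-aldehyde by a cyclic allylboronate.
4. The allylboronate ⇐ Cu-catalysed enantioselective borylative dearomatisation of N-Boc methyl pyrrole-2-carboxylate (key step).
5. The lactone-aldehyde ⇐ mono-allylation of symmetric decane-1,10-diol. Ring order: the pyrrole ring is carried through and never built; temporary γ-lactone, oxazolidinone and oxirane rings are formed in that order and all opened by the end.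

Assumption: locants C2–C5 and C1′–C13′ are those of the target (C2 bears the side chain, C5 the CH2OH). I do not specify which ligand antipode is needed in steps 2 and 3; the one that delivers the stated configuration is used (both are commercial).

## Route

**Step 1**
Reactants: 1, methyl 1H-pyrrole-2-carboxylate
Product: 2, 1-tert-butyl 2-methyl 1H-pyrrole-1,2-dicarboxylate
Conditions: Boc2O (1.2 equiv), DMAP (10 mol %), MeCN, rt
Reagents that add atoms: di-tert-butyl dicarbonate, CC(C)(C)OC(=O)OC(=O)OC(C)(C)C
Why: DMAP-catalysed N-acylation of the acidic pyrrole N–H; the carbamate lowers aromatic stabilisation for the conjugate borylation and later serves as the internal nucleophile in step 7.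

**Step 2**
Reactants: 2
Product: 3, 1-tert-butyl 2-methyl (2S,3S)-3-(4,4,5,5-tetramethyl-1,3,2-dioxaborolan-2-yl)-2,3-dihydro-1H-pyrrole-1,2-dicarboxylate (ester and Bpin trans)
Conditions: CuCl (5 mol %), QuinoxP* (5 mol %, antipode giving 3S), KOtBu (20 mol %), B2pin2 (1.5 equiv), tBuOH (2 equiv), THF, 30 °C; then KOtBu (0.3 equiv), tBuOH, rt; pH 7 work-up
Reagents that add atoms: bis(pinacolato)diboron, CC1(C)OB(OC1(C)C)B1OC(C)(C)C(C)(C)O1
Why: Proposed new method: the closest known reaction is the Cu(I)/bisphosphine-catalysed enantioselective borylative dearomatisation of N-acyl pyrrole-2-carboxylates, in which ligand-controlled syn-borylcupration of the ester-conjugated C=C sets the C–B centre (target C4) and the copper enolate is protonated; the untested element is the in-pot alkoxide equilibration of the ester carbon (target C5), which should convert any kinetically formed cis isomer into the less strained 2,3-trans boronate because that C–H is the only acidic site and is not conjugated to the enecarbamate.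

**Step 3**
Reactants: 4, decane-1,10-diol (3 equiv); 5, allyl acetate (1 equiv)
Product: 6, (10S)-tridec-12-ene-1,10-diol
Conditions: [Ir(cod)Cl]2 (2.5 mol %), Cl,MeO-BIPHEP (5 mol %, antipode giving 10S), 4-Cl-3-NO2-C6H3CO2H (10 mol %), Cs2CO3 (20 mol %), THF, 100 °C, sealed tube; excess 4 recovered
Reagents that add atoms: none (5 is a reactant)
Why: Krische transfer-hydrogenative carbonyl allylation, in which the alcohol is dehydrogenated in situ and the chiral cyclometalated π-allyl-iridium adds to the transient aldehyde through a closed chair to set C10′ (S); excess of the symmetric diol keeps the reaction at mono-allylation.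

**Step 4**
Reactants: 6
Product: 7, (4S)-tridecane-1,4,13-triol
Conditions: 9-BBN (3.5 equiv), THF, 0 °C → rt; then NaOH, H2O2, 0 °C → rt
Reagents that add atoms: hydrogen peroxide, OO
Why: Anti-Markovnikov hydroboration–oxidation of the terminal alkene (two equivalents of borane are consumed by the O–H groups); the carbinol stereocentre is not touched.

**Step 5**
Reactants: 7
Product: 8, 9-[(2S)-5-oxooxolan-2-yl]nonanal
Conditions: TEMPO (20 mol %), PhI(OAc)2 (3.5 equiv), CH2Cl2–MeCN (anhydrous), rt
Reagents that add atoms: none
Why: TEMPO/BAIB oxidises primary alcohols selectively over the secondary one; the γ-hydroxy aldehyde closes to a lactol that is oxidised on to the γ-lactone (oxidative lactonisation), while the remote aldehyde stays at the aldehyde level without water, and the C10′–O bond is untouched.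

**Step 6**
Reactants: 3; 8 (1.2 equiv)
Product: 9, 1-tert-butyl 2-methyl (2S,5S)-5-{(1S)-1-hydroxy-9-[(2S)-5-oxooxolan-2-yl]nonyl}-2,5-dihydro-1H-pyrrole-1,2-dicarboxylate (2,5-trans; carbinol threo to N)
Conditions: toluene, 50 °C, 24 h; aq. NH4Cl work-up
Reagents that add atoms: none
Why: Thermal aldehyde allylboration through a Zimmerman–Traxler chair, in which the new C2–C1′ bond forms on the face that carried boron (suprafacial, giving 2,5-trans), and the ring-fixed (Z)-γ-nitrogen axial with the aldehyde chain equatorial gives the syn (threo) amino alcohol, 1′S.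

**Step 7**
Reactants: 9
Product: 10, methyl (1R,5S,7aS)-3-oxo-1-{8-[(2S)-5-oxooxolan-2-yl]octyl}-5,7a-dihydro-1H,3H-pyrrolo[1,2-c][1,3]oxazole-5-carboxylate
Conditions: Tf2O (1.2 equiv), pyridine (3 equiv), CH2Cl2, −78 → 0 °C
Reagents that add atoms: none
Why: N-Boc neighbouring-group participation, in which the carbamate C=O displaces the secondary triflate intramolecularly (5-exo-tet SN2) with inversion at C1′ (S → R, the natural erythro relationship) and loss of isobutene, turning Boc into a base-labile bicyclic oxazolidinone.

**Step 8**
Reactants: 10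
Product: 11, (1R,5S,7aS)-1-[(9S)-9,12-dihydroxydodecyl]-5-(hydroxymethyl)-5,7a-dihydro-1H,3H-pyrrolo[1,2-c][1,3]oxazol-3-one
Conditions: LiBH4 (4 equiv), MeOH (2 equiv), THF, 0 °C → rt
Reagents that add atoms: none
Why: Borohydride reduction of the methyl ester to CH2OH and the γ-lactone to the 1,4-diol, leaving the cyclic carbamate and the isolated alkene intact (any carbamate migration to the new CH2OH would be harmless, since both isomers give 13 after steps 9–10).

**Step 9**
Reactants: 11
Product: 12, the 6,7-epoxide of 11 with the oxirane oxygen on the same face as the C5 CH2OH (anti to the C1 chain)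
Conditions: mCPBA (3 equiv), NaHCO3, ClCH2CH2Cl, 50 °C, cat. radical inhibitor
Reagents that add atoms: mCPBA, OOC(=O)c1cccc(Cl)c1
Why: Prilezhaev epoxidation of the deactivated 3-pyrroline alkene, where hydrogen bonding to the CH2OH and shielding of the other face by the C1′ chain favour the epoxide shown, and the facial outcome is not critical because both epoxides give the same diol in step 10.

**Step 10**
Reactants: 12
Product: 13, Broussonetine S, (2R,3R,4R,5R)-2-(hydroxymethyl)-5-[(1R,10S)-1,10,13-trihydroxytridecyl]pyrrolidine-3,4-diol
Conditions: 0.5 M H2SO4, 1,4-dioxane–H2O, 90 °C; then Ba(OH)2·8H2O (excess), reflux; Dowex 50W (H+), elute aq. NH3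
Reagents that add atoms: water, O
Why: Acid-catalysed SN2-type epoxide hydrolysis in which water attacks the oxirane carbon from the face anti to the substituent on the neighbouring N-bearing carbon (C4 for 12, C3 for the minor epoxide), so either epoxide gives the all-trans C2–C5 array, and Ba(OH)2 then hydrolyses the cyclic carbamate with retention at C1′.

## Compound list

1 | methyl 1H-pyrrole-2-carboxylate | COC(=O)c1ccc[nH]1 | starting material
2 | 1-tert-butyl 2-methyl 1H-pyrrole-1,2-dicarboxylate | COC(=O)c1cccn1C(=O)OC(C)(C)C | intermediate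
3 | 1-tert-butyl 2-methyl (2S,3S)-3-(pinacolatoboryl)-2,3-dihydro-1H-pyrrole-1,2-dicarboxylate | COC(=O)[C@H]1N(C(=O)OC(C)(C)C)C=C[C@@H]1B1OC(C)(C)C(C)(C)O1 | intermediate
4 | decane-1,10-diol | OCCCCCCCCCCO | starting material
5 | allyl acetate | CC(=O)OCC=C | starting material
6 | (10S)-tridec-12-ene-1,10-diol | OCCCCCCCCC[C@H](O)CC=C | intermediate
7 | (4S)-tridecane-1,4,13-triol | OCCC[C@@H](O)CCCCCCCCCO | intermediate
8 | 9-[(2S)-5-oxooxolan-2-yl]nonanal | O=CCCCCCCCC[C@H]1CCC(=O)O1 | intermediate
9 | 1-tert-butyl 2-methyl (2S,5S)-5-{(1S)-1-hydroxy-9-[(2S)-5-oxooxolan-2-yl]nonyl}-2,5-dihydro-1H-pyrrole-1,2-dicarboxylate | COC(=O)[C@@H]1C=C[C@@H]([C@@H](O)CCCCCCCC[C@H]2CCC(=O)O2)N1C(=O)OC(C)(C)C | intermediate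
10 | methyl (1R,5S,7aS)-3-oxo-1-{8-[(2S)-5-oxooxolan-2-yl]octyl}-5,7a-dihydro-1H,3H-pyrrolo[1,2-c][1,3]oxazole-5-carboxylate | COC(=O)[C@@H]1C=C[C@H]2[C@@H](CCCCCCCC[C@H]3CCC(=O)O3)OC(=O)N12 | intermediate
11 | (1R,5S,7aS)-1-[(9S)-9,12-dihydroxydodecyl]-5-(hydroxymethyl)-5,7a-dihydro-1H,3H-pyrrolo[1,2-c][1,3]oxazol-3-one | OC[C@@H]1C=C[C@H]2[C@@H](CCCCCCCC[C@H](O)CCCO)OC(=O)N12 | intermediate
12 | 6,7-epoxide of 11, oxirane O syn to the C5 CH2OH | OC[C@@H]1[C@@H]2O[C@@H]2[C@H]3[C@@H](CCCCCCCC[C@H](O)CCCO)OC(=O)N13 | intermediate
13 | Broussonetine S | OCCC[C@@H](O)CCCCCCCC[C@@H](O)[C@H]1N[C@H](CO)[C@@H](O)[C@@H]1O | target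

## Summary

Total steps: 10. Longest linear sequence: 8 (steps 3–10 from decane-1,10-diol; 7 from the pyrrole ester).

Steps most likely to fail, with fallbacks:

1. **Step 2** (dearomative borylation with the required 2,3-trans relationship; the allylboronate may not survive the alkoxide equilibration). Fallback: Birch-type partial reduction (Li/NH3, NH4Cl) of dimethyl N-Boc-pyrrole-2,5-dicarboxylate to the C2-symmetric trans-2,5-diester, enzymatic resolution, then mono-Weinreb amide, chain Grignard and ketone reduction to build C1′.
2. **Step 7** (inversion to the more hindered cis-oxazolidinone; competing elimination and re-aromatisation to a pyrrole). Fallback: oxidise the C1′ alcohol of 9 to the ketone (Dess–Martin) and set 1′R by reagent-controlled reduction (CBS), carrying N-Boc to a final acidic deprotection.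
3. **Step 10** (regioselective opening of a deactivated epoxide). Fallback: OsO4/NMO syn-dihydroxylation of 11 (primary OH protected), cyclic sulfate formation, and carboxylate opening to invert one carbinol; this is also convergent because the carboxylate attacks anti to the adjacent ring substituent.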